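The target's two lactone stereocentres have the same configuration as 2‑deoxy‑D‑ribono‑1,4‑lactone, so no inversion is needed on the east side.

The route rests on cutting the chain on both sides of C8: the C7–C8 bond to the (6E)-alkene and the C9–C10 bond to the exocyclic alkene of the γ-lactone ring. Because the acetoxy carbon C8 lies between alkenyl carbon C7 and the C9 methylene that leads to alkylidene carbon C10, a vinylboronate can supply C8–C9. One palladium-catalysed conjunctive coupling joins a nerol-derived alkenyl group, the vinyl unit and a lactone enol triflate, forming both bonds and leaving C8 as a configured C–B bond that becomes the acetate. The precursor is the bis(alkenyl) boron ate complex from a 7-lithio-diene and vinylboronic pinacol ester, together with the (E)-triflyloxymethylene lactone made from 2-deoxy-D-ribonolactone.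

Key step: step 13

Remarks on the chemistry (stated before the steps):
- Numbering: C1 is the ester-bearing CH2, C2=C3 the (Z)-alkene, C6=C7 the (E)-alkene, C8 the acetoxy carbon, C9 the methylene, C10 the exocyclic alkene carbon; C11 is lactone C3, the carbinol is lactone C4 and the isobutenyl-bearing carbon is lactone C5.
- Lithium reagent 19 has lithium trans to C5, the same spatial arrangement as the (6E)-iodide 9 and the (6E)-product. By the sequence rules it is 6Z (named 2Z from the lithium end), because the methyl carbon outranks lithium.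
- Iodine–lithium exchange leaves one equivalent of LiI beside the ate complex. Halide blocks the cationic palladium intermediate, so KOTf is added as a halide scavenger.
- Assumption: by analogy with aryl and alkenyl migrating groups, the (Rp,Rp) antipode of the MandyPhos ligand is expected to give (S)-C8. This is to be confirmed on alcohol 22 by Mosher ester analysis before material is committed; both antipodes are commercial.

**West fragment**

Step 1
Reactants: 1 nerol
Product: 2 tert-butyl{[(2Z)-3,7-dimethylocta-2,6-dien-1-yl]oxy}dimethylsilane (neryl TBS ether)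
Conditions: TBSCl, imidazole, CH2Cl2, 0 °C to rt
Reagents that add atoms: tert-butyldimethylsilyl chloride, CC(C)(C)[Si](C)(C)Cl
Why: Imidazole-promoted silylation of the primary allylic alcohol is routine and gives the base-stable ether needed for the later organolithium steps.

Step 2
Reactants: 2 neryl TBS ether
Product: 3 tert-butyl{[(2Z)-5-(3,3-dimethyloxiran-2-yl)-3-methylpent-2-en-1-yl]oxy}dimethylsilane (6,7-epoxide; racemic at the oxirane CH)
Conditions: mCPBA (1.0 equiv), NaHCO3, CH2Cl2, −20 to 0 °C
Reagents that add atoms: 3-chloroperbenzoic acid, OOC(=O)c1cccc(Cl)c1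
Why: Prilezhaev epoxidation with one equivalent of peracid should favour the remote 6,7-alkene because the 2,3-alkene is deactivated by the allylic silyloxy group; the new oxirane centre is excised in step 3.

Step 3
Reactants: 3 6,7-epoxide
Product: 4 (4Z)-6-[(tert-butyldimethylsilyl)oxy]-4-methylhex-4-enal
Conditions: H5IO6, THF/H2O, 0 °C
Reagents that add atoms: none
Why: Periodic acid opens the trisubstituted epoxide and cleaves the resulting glycol in the same flask (Malaprade-type cleavage), releasing acetone and the C6 aldehyde without touching the (2Z)-alkene.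

Step 4
Reactants: 4 aldehyde
Product: 5 tert-butyl{[(2Z)-7,7-dibromo-3-methylhepta-2,6-dien-1-yl]oxy}dimethylsilane
Conditions: CBr4, PPh3, Et3N, CH2Cl2, 0 °C
Reagents that add atoms: carbon tetrabromide, BrC(Br)(Br)Br
Why: Corey–Fuchs dibromo-olefination of an unhindered aldehyde, with triethylamine buffering the medium so that the allylic silyl ether survives.

Step 5
Reactants: 5 dibromoalkene
Product: 7 tert-butyldimethyl{[(2Z)-3-methyloct-2-en-6-yn-1-yl]oxy}silane, via lithium acetylide 6 (not isolated)
Conditions: n-BuLi (2.1 equiv), THF, −78 °C; then MeI, −78 °C to rt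
Reagents that add atoms: iodomethane, CI
Why: Second stage of the Corey–Fuchs sequence: bromine–lithium exchange and Fritsch–Buttenberg–Wiechell rearrangement give the lithium acetylide, which is C-methylated by iodomethane.

Step 6
Reactants: 7 methyl alkyne
Product: 9 tert-butyl{[(2Z,6E)-7-iodo-3-methylocta-2,6-dien-1-yl]oxy}dimethylsilane, via alkenylzirconocene chloride 8 (not isolated)
Conditions: Cp2Zr(H)Cl (2 equiv), THF, 50 °C; then I2, THF, 0 °C
Reagents that add atoms: iodine, II
Why: syn-Hydrozirconation of the 2-alkyne, equilibrated by excess hydride so that zirconium ends on the less hindered methyl-bearing C7, followed by iodinolysis with retention should give the (6E)-iodide; the trisubstituted alkene and the silyl ether are inert.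

**East fragment**

Step 7
Reactants: 10 2-deoxy-D-ribono-1,4-lactone
Product: 11 (4S,5R)-4-[(tert-butyldimethylsilyl)oxy]-5-{[(tert-butyldimethylsilyl)oxy]methyl}dihydrofuran-2(3H)-one
Conditions: TBSCl (2.4 equiv), imidazole, DMF, rt
Reagents that add atoms: tert-butyldimethylsilyl chloride, CC(C)(C)[Si](C)(C)Cl
Why: Imidazole-promoted bis-silylation of both hydroxyl groups; the two stereocentres come from the carbohydrate and are untouched.

Step 8
Reactants: 11 bis-silyl lactone
Product: 12 (4S,5R)-4-[(tert-butyldimethylsilyl)oxy]-5-(hydroxymethyl)dihydrofuran-2(3H)-one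
Conditions: TFA/H2O/THF (1:1:4), 0 °C
Reagents that add atoms: none
Why: Acid-catalysed solvolysis of silyl ethers is governed by steric access, so the primary ether should be cleaved well before the secondary one (selective desilylation), and the lactone is stable to cold aqueous acid.

Step 9
Reactants: 12 primary alcohol
Product: 13 (2S,3S)-3-[(tert-butyldimethylsilyl)oxy]-5-oxotetrahydrofuran-2-carbaldehyde
Conditions: Dess–Martin periodinane, NaHCO3, CH2Cl2, 0 °C to rt; used crude
Reagents that add atoms: none
Why: Dess–Martin oxidation under buffered, non-basic conditions should give the aldehyde without epimerising the carbon next to it or eliminating the β-silyloxy group (the changed descriptor reflects priorities only).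

Step 10
Reactants: 13 aldehyde
Product: 14 (4S,5R)-4-[(tert-butyldimethylsilyl)oxy]-5-(2-methylprop-1-en-1-yl)dihydrofuran-2(3H)-one
Conditions: i-PrPPh3I, n-BuLi, THF, 0 °C; then 13, −78 to 0 °C
Reagents that add atoms: isopropyltriphenylphosphonium iodide, CC(C)[P+](c1ccccc1)(c1ccccc1)c1ccccc1.[I-]
Why: Wittig olefination with the non-stabilised isopropylidene ylide is much faster at the aldehyde than at the lactone carbonyl at −78 °C and creates no new stereo-element because the ylide carbon carries two methyl groups; lactone C5 keeps the carbohydrate configuration.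

Step 11
Reactants: 14 isobutenyl lactone
Product: 16 (3E,4S,5R)-4-[(tert-butyldimethylsilyl)oxy]-3-(hydroxymethylidene)-5-(2-methylprop-1-en-1-yl)dihydrofuran-2(3H)-one (enol form of the α-formyl lactone), via lithium lactone enolate 15 (not isolated)
Conditions: LiN(SiMe3)2 (1.1 equiv), THF, −78 °C; HCO2CH2CF3, −78 to −20 °C; aq. NH4Cl
Reagents that add atoms: 2,2,2-trifluoroethyl formate, O=COCC(F)(F)F
Why: Crossed Claisen C-formylation of the lithium enolate with an activated formate; at −78 °C the five-ring enolate should not expel the β-silyloxy group, and the product is held as its stabilised β-dicarbonyl anion until the quench.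

Step 12
Reactants: 16 hydroxymethylene lactone
Product: 17 (E)-[(4S,5R)-4-[(tert-butyldimethylsilyl)oxy]-5-(2-methylprop-1-en-1-yl)-2-oxodihydrofuran-3(2H)-ylidene]methyl trifluoromethanesulfonate
Conditions: Tf2O, i-Pr2NEt, CH2Cl2, −78 °C
Reagents that add atoms: trifluoromethanesulfonic anhydride, O=S(=O)(OS(=O)(=O)C(F)(F)F)C(F)(F)F
Why: Enol triflate formation under non-chelating amine conditions should place the triflyloxy group anti to the lactone carbonyl, the arrangement an exocyclic five-ring enolate prefers because it cannot chelate and minimises dipole repulsion; the (E) geometry is to be confirmed by NOE before use.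

**Union and endgame**

Step 13
Reactants: 9 (2Z,6E)-alkenyl iodide; 18 vinylboronic acid pinacol ester; 17 (E)-enol triflate
Product: 21 (8S)-C8 pinacol boronate with both halves joined [(2Z,6E,10E)-1-silyloxy-3,7-dimethyl-deca-2,6-diene carrying B(pin) at C8 and the silylated lactone as the C10 alkylidene], via 7-lithiodiene 19 (not isolated), via lithium vinyl(alkenyl)borate 20 (not isolated)
Conditions: 9, t-BuLi (2.0 equiv), Et2O, −78 °C; 18 (1.0 equiv), −78 °C to rt; solvent exchange to THF; KOTf (2 equiv), Pd(OAc)2 (3 mol %), (Rp,Rp)-MandyPhos {1,1′-bis[bis(4-methoxy-3,5-dimethylphenyl)phosphino]-2,2′-bis[(S)-α-(dimethylamino)benzyl]ferrocene, 3.6 mol %}, 17 (0.8 equiv, limiting), THF, 40–60 °C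
Reagents that add atoms: none
Why: Iodine–lithium exchange with retention gives 19, which adds to boron of 18 to form ate complex 20; oxidative addition of the activated triflate 17 to zerovalent palladium (from Pd(OAc)2 and the diphosphine) gives a cationic alkenylpalladium that binds the vinyl group of 20 and induces an anti 1,2-metallate shift of the C7 alkenyl group from boron to C8, after which reductive elimination forms C9–C10. The closest known reaction type is the palladium/MandyPhos conjunctive cross-coupling of bis(alkenyl)borates with alkenyl triflates, which delivers α-chiral allylic boronates. No ring is closed. The C8 stereocentre is set by the chiral ferrocenyl diphosphine (catalyst control through the face of the bound vinyl group), and the two remote lactone centres should not override it. The step needs the unsubstituted vinyl group rather than the trisubstituted alkenyl group as the palladium-bound acceptor (secured by sterics), retention of both alkene geometries (exchange, migration and oxidative addition are stereoretentive) and suppression of direct Suzuki-type transfer (pinacol on boron and the chelating ligand). KOTf removes the iodide that would otherwise occupy the cationic palladium, and with the triflate as limiting partner the lactone meets only the ate complex and never a free organolithium.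

Step 14
Reactants: 21 C8 boronate
Product: 22 (8S)-C8 alcohol, bis-TBS ether (C1–OTBS and lactone C4–OTBS)
Conditions: NaBO3·4H2O, THF/H2O (1:1), 0 °C to rt
Reagents that add atoms: sodium perborate, [Na+].[O-]OB=O
Why: Perborate oxidation of the C–B bond proceeds by 1,2-migration of C8 from boron to oxygen with retention and without allylic transposition, and the weakly basic reagent should spare the alkylidene lactone from conjugate epoxidation and hydrolysis.

Step 15
Reactants: 22 C8 alcohol
Product: 23 (8S)-C8 acetate, bis-TBS ether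
Conditions: Ac2O, pyridine, DMAP (cat.), CH2Cl2, 0 °C to rt
Reagents that add atoms: acetic anhydride, CC(=O)OC(C)=O
Why: DMAP-catalysed acetylation (nucleophilic acyl transfer) of the only free hydroxyl group; the C8 configuration is not touched.

Step 16
Reactants: 23 acetate bis-TBS ether
Product: 24 (8S)-8-acetoxy diol (free C1–OH and lactone C4–OH)
Conditions: HF·pyridine, pyridine, THF, 0 °C to rt
Reagents that add atoms: none
Why: Fluoride-driven Si–O cleavage under buffered HF·pyridine should remove both silyl ethers while the allylic acetate, the lactone and the allylic C–O bonds stay intact, which basic fluoride sources would endanger.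

Step 17
Reactants: 24 diol; 25 (E)-3-methylpent-2-enoic acid (1.05 equiv)
Product: 26 target CNP0168501.1
Conditions: DIC, DMAP (0.1 equiv), CH2Cl2, −20 to 0 °C
Reagents that add atoms: none
Why: Steglich esterification with about one equivalent of acid should acylate the unhindered primary allylic C1 hydroxyl far faster than the secondary ring hydroxyl, which is flanked by lactone C5 and the alkylidene carbon; without strong base the (E)-geometry of the acid is kept.

**Compound list**

1 | nerol, (2Z)-3,7-dimethylocta-2,6-dien-1-ol | CC(C)=CCC/C(C)=C\CO | starting material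
2 | neryl TBS ether | CC(C)=CCC/C(C)=C\CO[Si](C)(C)C(C)(C)C | intermediate
3 | 6,7-epoxyneryl TBS ether (racemic at oxirane CH) | CC1(C)OC1CC/C(C)=C\CO[Si](C)(C)C(C)(C)C | intermediate
4 | (4Z)-6-[(tert-butyldimethylsilyl)oxy]-4-methylhex-4-enal | O=CCC/C(C)=C\CO[Si](C)(C)C(C)(C)C | intermediate
5 | (2Z)-7,7-dibromo-3-methylhepta-2,6-dienyl TBS ether | BrC(Br)=CCC/C(C)=C\CO[Si](C)(C)C(C)(C)C | intermediate
6 | lithium acetylide of the C6–C7 alkyne (not isolated) | [Li]C#CCC/C(C)=C\CO[Si](C)(C)C(C)(C)C | intermediate
7 | (2Z)-3-methyloct-2-en-6-ynyl TBS ether | CC#CCC/C(C)=C\CO[Si](C)(C)C(C)(C)C | intermediate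
8 | chlorobis(cyclopentadienyl)[(2E,6Z)-8-(TBS-oxy)-6-methylocta-2,6-dien-2-yl]zirconium (not isolated; Cp drawn σ-bonded) | Cl[Zr](/C(C)=C/CC/C(C)=C\CO[Si](C)(C)C(C)(C)C)(C1C=CC=C1)C1C=CC=C1 | intermediate
9 | (2Z,6E)-7-iodo-3-methylocta-2,6-dienyl TBS ether | I/C(C)=C/CC/C(C)=C\CO[Si](C)(C)C(C)(C)C | intermediate
10 | 2-deoxy-D-ribono-1,4-lactone, (4S,5R)-4-hydroxy-5-(hydroxymethyl)dihydrofuran-2(3H)-one | O=C1C[C@H](O)[C@@H](CO)O1 | starting material
11 | 3,5-bis-O-TBS-2-deoxy-D-ribonolactone | O=C1C[C@H](O[Si](C)(C)C(C)(C)C)[C@@H](CO[Si](C)(C)C(C)(C)C)O1 | intermediate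
12 | 3-O-TBS-2-deoxy-D-ribonolactone (free primary OH) | O=C1C[C@H](O[Si](C)(C)C(C)(C)C)[C@@H](CO)O1 | intermediate
13 | (2S,3S)-3-(TBS-oxy)-5-oxotetrahydrofuran-2-carbaldehyde | O=C1C[C@H](O[Si](C)(C)C(C)(C)C)[C@@H](C=O)O1 | intermediate
14 | (4S,5R)-4-(TBS-oxy)-5-(2-methylprop-1-enyl)dihydrofuran-2(3H)-one | O=C1C[C@H](O[Si](C)(C)C(C)(C)C)[C@@H](C=C(C)C)O1 | intermediate
15 | lithium enolate of 14 (not isolated) | [Li]OC1=C[C@H](O[Si](C)(C)C(C)(C)C)[C@@H](C=C(C)C)O1 | intermediate
16 | (3E,4S,5R)-3-(hydroxymethylidene) lactone (enol of the α-formyl lactone) | O/C=C1/C(=O)O[C@H](C=C(C)C)[C@H]1O[Si](C)(C)C(C)(C)C | intermediate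
17 | (E)-triflyloxymethylene lactone, TBS ether at lactone C4 | FC(F)(F)S(=O)(=O)O/C=C1/C(=O)O[C@H](C=C(C)C)[C@H]1O[Si](C)(C)C(C)(C)C | intermediate
18 | vinylboronic acid pinacol ester | C=CB1OC(C)(C)C(C)(C)O1 | starting material
19 | [(2Z,6Z)-8-(TBS-oxy)-6-methylocta-2,6-dien-2-yl]lithium, lithium trans to C5 (not isolated) | [Li]/C(C)=C/CC/C(C)=C\CO[Si](C)(C)C(C)(C)C | intermediate
20 | lithium (vinyl)(alkenyl)(pinacolato)borate (not isolated) | [Li+].C=C[B-]1(/C(C)=C/CC/C(C)=C\CO[Si](C)(C)C(C)(C)C)OC(C)(C)C(C)(C)O1 | intermediate
21 | (8S)-C8 allylic pinacol boronate, (2Z,6E,10E), bis-TBS | CC(C)(C)[Si](C)(C)OC/C=C(/C)CC/C=C(\C)[C@H](C/C=C1/C(=O)O[C@H](C=C(C)C)[C@H]1O[Si](C)(C)C(C)(C)C)B2OC(C)(C)C(C)(C)O2 | intermediate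
22 | (8S)-C8 alcohol, bis-TBS | CC(C)(C)[Si](C)(C)OC/C=C(/C)CC/C=C(\C)[C@H](C/C=C1/C(=O)O[C@H](C=C(C)C)[C@H]1O[Si](C)(C)C(C)(C)C)O | intermediate
23 | (8S)-C8 acetate, bis-TBS | CC(C)(C)[Si](C)(C)OC/C=C(/C)CC/C=C(\C)[C@H](C/C=C1/C(=O)O[C@H](C=C(C)C)[C@H]1O[Si](C)(C)C(C)(C)C)OC(C)=O | intermediate
24 | (8S)-8-acetoxy diol (C1–OH and lactone C4–OH free) | OC/C=C(/C)CC/C=C(\C)[C@H](C/C=C1/C(=O)O[C@H](C=C(C)C)[C@H]1O)OC(C)=O | intermediate
25 | (E)-3-methylpent-2-enoic acid | CC/C(C)=C/C(=O)O | starting material
26 | target: (2Z,6E,8S,10E)-8-acetoxy-10-[(4S,5R)-4-hydroxy-5-(2-methylprop-1-enyl)-2-oxodihydrofuran-3(2H)-ylidene]-3,7-dimethyldeca-2,6-dienyl (E)-3-methylpent-2-enoate | CC/C(C)=C/C(=O)OC/C=C(/C)CC/C=C(\C)[C@H](C/C=C1/C(=O)O[C@H](C=C(C)C)[C@H]1O)OC(C)=O | target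

**Count and risks**

Total step count: 17. Longest linear sequence: 11 steps (steps 1–6 or 7–12, then 13–17).

The three steps most likely to fail:

1. Step 13. The electron-poor β-triflyloxy enoate may react with the ate complex by uncatalysed conjugate addition–elimination, which would give the same constitution without control of C8. Direct transfer of an alkenyl group from boron to palladium, loss of geometry at the palladated enoate carbon, or ionisation of the allylic lactone C–O bond by zerovalent palladium could also erode the outcome.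
   Fallback: an aldol-condensation route to the alkylidene lactone, which sets out from iodide 9 and lactone 14 and comes back at alcohol 22. Lithiated 9 (that is, 19) is acylated with N-methoxy-N-methyl-3-[(4-methoxybenzyl)oxy]propanamide to give the α-methyl enone F1. Reduction with catecholborane and (R)-2-methyl-CBS-oxazaborolidine should give the (8S)-allylic alcohol F2 (alkenyl as the large group). TESCl/imidazole gives the triethylsilyl ether F3. DDQ in buffered CH2Cl2/H2O removes the 4-methoxybenzyl group to give the primary alcohol F4. Dess–Martin oxidation gives the β-silyloxy aldehyde F5. Addition of F5 to lithium enolate 15 (from 14) at −78 °C gives the aldol adduct F6 as a mixture of carbinol epimers. Mesylation and DBU-promoted elimination should give the (E)-alkylidene lactone F7. PPTS in MeOH at 0 °C then removes only the triethylsilyl group and gives 22.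

2. Step 10. The basic, hindered ylide may deprotonate the aldehyde α-carbon, leading to epimerisation at lactone C5 or β-elimination of the silyloxy group before olefination.
   Fallback: sets out from aldehyde 13 and comes back at lactone 14. Non-basic Takai–Lombardo methylenation (Zn, CH2Br2, TiCl4, THF/CH2Cl2, 0 °C) gives the vinyl lactone F8. Cross-metathesis in 2-methyl-2-butene with the second-generation Grubbs catalyst, (H2IMes)(PCy3)Cl2Ru=CHPh, converts the vinyl group into the 2-methylprop-1-enyl group of 14.

3. Step 11. The lactone enolate may expel the β-silyloxy group (elimination to a butenolide) or be formylated on oxygen.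
   Fallback: sets out from lactone 14 and comes back at hydroxymethylene lactone 16. Condensation with tert-butoxybis(dimethylamino)methane (toluene, 70 °C), which needs no preformed enolate, gives the (E)-dimethylaminomethylene lactone F9. Brief hydrolysis with dilute HCl in THF at 0 °C gives 16.

Further compounds
F1 | step 13 | (2Z,6E)-enone, 1-(TBS-oxy)-10-[(4-methoxybenzyl)oxy]-3,7-dimethyldeca-2,6-dien-8-one | CC(C)(C)[Si](C)(C)OC/C=C(/C)CC/C=C(\C)C(=O)CCOCc1ccc(OC)cc1
F2 | step 13 | (8S)-allylic alcohol | CC(C)(C)[Si](C)(C)OC/C=C(/C)CC/C=C(\C)[C@H](CCOCc1ccc(OC)cc1)O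
F3 | step 13 | (8S)-triethylsilyl ether | CC(C)(C)[Si](C)(C)OC/C=C(/C)CC/C=C(\C)[C@H](CCOCc1ccc(OC)cc1)O[Si](CC)(CC)CC
F4 | step 13 | (8S)-8-(triethylsilyloxy) primary alcohol at C10 | CC(C)(C)[Si](C)(C)OC/C=C(/C)CC/C=C(\C)[C@H](CCO)O[Si](CC)(CC)CC
F5 | step 13 | (8S)-8-(triethylsilyloxy) C10 aldehyde | CC(C)(C)[Si](C)(C)OC/C=C(/C)CC/C=C(\C)[C@H](CC=O)O[Si](CC)(CC)CC
F6 | step 13 | aldol adduct (epimers at C10 and lactone C3) | CC(C)(C)[Si](C)(C)OC/C=C(/C)CC/C=C(\C)[C@H](CC(O)C1C(=O)O[C@H](C=C(C)C)[C@H]1O[Si](C)(C)C(C)(C)C)O[Si](CC)(CC)CC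
F7 | step 13 | (10E)-alkylidene lactone with C8–OTES, bis-TBS | CC(C)(C)[Si](C)(C)OC/C=C(/C)CC/C=C(\C)[C@H](C/C=C1/C(=O)O[C@H](C=C(C)C)[C@H]1O[Si](C)(C)C(C)(C)C)O[Si](CC)(CC)CC
F8 | step 10 | (4S,5R)-4-(TBS-oxy)-5-vinyldihydrofuran-2(3H)-one | O=C1C[C@H](O[Si](C)(C)C(C)(C)C)[C@@H](C=C)O1
F9 | step 11 | (E)-3-(dimethylaminomethylene) lactone | CN(C)/C=C1/C(=O)O[C@H](C=C(C)C)[C@H]1O[Si](C)(C)C(C)(C)C
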